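**Strategy.** The target is a diaryl ether whose hydroxyls at C1 of ring A (the dibromo ring) and C2' of ring B (the tribromo ring) both flank the bridging oxygen (C6–O–C1'). Each hydroxyl is therefore traced back to a formyl group. The ring B aldehyde first activates fluoride displacement to build the ether. Both aldehydes are then excised in one peracid oxidation that forms the C1–O and C2'–O bonds by aryl carbon-to-oxygen migration. The precursor is the bis-aldehyde 3-bromo-2-(2-formylphenoxy)benzaldehyde, which already carries the C6' bromine. The freed hydroxyls then steer the four remaining bromines to C2, C4, C3' and C5'.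

Key step: step 2

Assumption: locants follow the target as drawn. Ring A has the hydroxyl at C1, bromine at C2 and C4, and the ether oxygen at C6; ring B has the ether oxygen at C1', the hydroxyl at C2', and bromine at C3', C5' and C6'. The oxidation is run with a peracid, because alkaline hydrogen peroxide is unreliable for benzaldehydes that lack a free ortho or para hydroxyl.

**Step 1**
Reactants: 1 salicylaldehyde (2-hydroxybenzaldehyde); 2 3-bromo-2-fluorobenzaldehyde
Product: 3 3-bromo-2-(2-formylphenoxy)benzaldehyde
Conditions: K2CO3 (1.5 equiv), dry DMF, 90–100 °C, N2
Reagents that add atoms: none
Why: Nucleophilic aromatic substitution (SNAr); the ortho formyl group of 2 stabilises the Meisenheimer adduct and fluoride is the best leaving group, whereas the C–Br bond (meta to the formyl group) is not activated, and neither aldehyde is enolisable, so dry carbonate should cause no condensation chemistry.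

**Step 2**
Reactants: 3 3-bromo-2-(2-formylphenoxy)benzaldehyde
Product: 5 3-bromo-2-(2-hydroxyphenoxy)phenol, via bis-formate 4 (not isolated)
Conditions: mCPBA (3 equiv), CH2Cl2, 0 °C to 40 °C; aq Na2SO3 work-up; then HCl (cat.), MeOH, rt
Reagents that add atoms: mCPBA (3-chloroperoxybenzoic acid), O=C(OO)c1cccc(Cl)c1
Why: The peracid adds to each formyl carbon to give a peroxyhemiacetal (Criegee adduct), from which the aryl group shifts from carbon to oxygen as 3-chlorobenzoate departs, so that C1 of ring A and C2' of ring B become O-formylated; acid-catalysed methanolysis then removes both formyl groups as methyl formate. The closest known reaction type is the Baeyer–Villiger (Dakin-type) oxidation of ortho-alkoxy and ortho-aryloxy benzaldehydes to phenols through aryl formates. No ring is closed and no stereocenter is created. The selectivity required is aryl over hydride migration at both aldehydes; it is secured by the bridging ether oxygen, whose lone pair sits ortho to each migrating carbon and stabilises the electron-deficient transition state, and by the non-basic peracid medium, which disfavours the hydride-shift path to the carboxylic acid. The C6' bromine is meta to the migrating C2' and withdraws only inductively, so the ring B aldehyde should react more slowly but along the same course, hence the excess of peracid and gentle heating. The phenols stay masked as formates until the excess peracid has been reduced, which should protect the electron-rich product from over-oxidation.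

**Step 3**
Reactants: 5 3-bromo-2-(2-hydroxyphenoxy)phenol
Product: 6 3,4,6-tribromo-2-(3,5-dibromo-2-hydroxyphenoxy)phenol (target)
Conditions: Br2 (4.05 equiv, slow addition), AcOH, rt, dark
Reagents that add atoms: bromine, BrBr
Why: Electrophilic aromatic bromination; each hydroxyl is the strongest director on its ring and should send bromine to its free ortho and para positions (C2 and C4 on ring A, C3' and C5' on ring B, the latter two also ortho and para to the C6' bromine), while C3, C5 and C4' are meta to a hydroxyl and each ring is deactivated once it has taken two bromines.

**Compound list**
1 | salicylaldehyde (2-hydroxybenzaldehyde) | O=Cc1ccccc1O | starting material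
2 | 3-bromo-2-fluorobenzaldehyde | O=Cc1cccc(Br)c1F | starting material
3 | 3-bromo-2-(2-formylphenoxy)benzaldehyde | O=Cc1ccccc1Oc1c(Br)cccc1C=O | intermediate
4 | 3-bromo-2-[2-(formyloxy)phenoxy]phenyl formate (bis-formate, not isolated) | O=COc1ccccc1Oc1c(Br)cccc1OC=O | intermediate
5 | 3-bromo-2-(2-hydroxyphenoxy)phenol | Oc1ccccc1Oc1c(O)cccc1Br | intermediate
6 | 3,4,6-tribromo-2-(3,5-dibromo-2-hydroxyphenoxy)phenol | Oc1c(Br)cc(Br)cc1Oc1c(O)c(Br)cc(Br)c1Br | target

**Total step count:** 3
**Longest linear sequence:** 3 steps (1 or 2 → 3 → 5 → 6)

**Steps most likely to fail**

Step 2 (key step). The risk is that hydride migration, or collapse of the peracid adduct without rearrangement, competes with aryl migration at the slower ring B aldehyde, so that a carboxylic acid forms there instead of a formate. The fallback sets out from 3 and replaces the migrating-group competition by one that aryl wins easily. Addition of MeMgBr (2.2 equiv, THF, −78 to 0 °C) to both aldehydes should give the diol 1-[3-bromo-2-[2-(1-hydroxyethyl)phenoxy]phenyl]ethan-1-ol F1 as a mixture of diastereomers, which does not matter. Oxidation with Dess–Martin periodinane (CH2Cl2, rt) should give the diketone 1-[2-(2-acetyl-6-bromophenoxy)phenyl]ethan-1-one F2. Baeyer–Villiger oxidation of F2 (mCPBA, cat. CF3CO2H, CH2Cl2, rt), where methyl is a far poorer migrating group than the oxygen-substituted aryl, should give the diacetate 2-(2-acetoxyphenoxy)-3-bromophenyl acetate F3. Acid-catalysed methanolysis (HCl cat., MeOH) then returns to the route at 5.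

Step 3. The risk is incomplete or excessive bromination, or attack para to the ether oxygen, which would give a mixture of closely related polybromides that is hard to separate. The fallback sets out from 5 and stages the halogenation with reagent control. Tetrabutylammonium tribromide, Bu4NBr3 (2 equiv, CH2Cl2/MeOH, rt), a mild para-selective brominating agent for phenols, should give 3,4-dibromo-2-(5-bromo-2-hydroxyphenoxy)phenol F4, which is purified. The two remaining positions ortho to the hydroxyls are then brominated with NBS (2 equiv) and catalytic diisopropylamine (CH2Cl2, 0 °C), an ortho-directing protocol for phenols, rejoining the route at 6.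

Step 1. The risk is slow or incomplete fluoride displacement, because the formyl-conjugated, chelated phenoxide of 1 is a weak nucleophile and the fluoride of 2 is flanked on both sides, with degradation of the aldehydes on forcing. The fallback sets out from 2 and uses 2-(hydroxymethyl)phenol (saligenin, OCc1ccccc1O), whose phenoxide is not deactivated by a formyl group. Under K2CO3 in DMF at 70–80 °C it should arylate selectively at the phenolic oxygen to give 3-bromo-2-[2-(hydroxymethyl)phenoxy]benzaldehyde F5. Oxidation of the benzylic alcohol with MnO2 (CH2Cl2, rt) then returns to the route at 3, so the key step is kept unchanged.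

**Further compounds**
F1 | step 2 | 1-[3-bromo-2-[2-(1-hydroxyethyl)phenoxy]phenyl]ethan-1-ol (mixture of diastereomers, configuration not controlled) | CC(O)c1ccccc1Oc1c(Br)cccc1C(C)O
F2 | step 2 | 1-[2-(2-acetyl-6-bromophenoxy)phenyl]ethan-1-one | CC(=O)c1ccccc1Oc1c(Br)cccc1C(C)=O
F3 | step 2 | 2-(2-acetoxyphenoxy)-3-bromophenyl acetate | CC(=O)Oc1ccccc1Oc1c(OC(C)=O)cccc1Br
F4 | step 3 | 3,4-dibromo-2-(5-bromo-2-hydroxyphenoxy)phenol | Oc1ccc(Br)cc1Oc1c(O)ccc(Br)c1Br
F5 | step 1 | 3-bromo-2-[2-(hydroxymethyl)phenoxy]benzaldehyde | OCc1ccccc1Oc1c(Br)cccc1C=O
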